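**Retrosynthetic overview**
1. Target 24 ⇐ 23 (hydrogenolysis of two benzyl ethers) ⇐ 22 (acetylation of the tertiary OH).
2. The oxolane, the only ring of the target, is closed in 22 by a 5-exo intramolecular oxa-Michael (1,6-) addition of the primary OH to p-quinone methide 20, followed by O-methylation.
3. The quinone methide precursor, triol 18, comes from lactone 12 and aryllithium 16 (C2–aryl bond) with ketone reduction.
4. Lactone 12 ⇐ hydroxy lactone 8 + BnOCH2Cl 10 (C3, dianion alkylation trans to OH); 8 ⇐ (S)-malic acid via dioxolanone 4 + benzyl bromide 2 (C4, alkylation with retention).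
5. Ring order: the dioxolanone (step 2) and lactone (step 4) are temporary; the oxolane of the target is formed once, in step 10.

Assumption: a sequence run in one flask without isolating the intermediate counts as one step. Atom labels C2–C5 and C9 (the CH2O carbon on C3) refer to the oxolane numbering of the target (O1, C2 aryl, C3, C4 acetate, C5).

**Route**

Step 1
Reactants: 1 [4-(benzyloxy)-3-methoxyphenyl]methanol
Product: 2 1-(benzyloxy)-4-(bromomethyl)-2-methoxybenzene
Conditions: PBr3 (0.4 equiv), Et2O, 0 °C, 1 h; used without chromatography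
Reagents that add atoms: phosphorus tribromide, BrP(Br)Br
Why: Bromination of an electron-rich benzylic alcohol with PBr3 (substitution of the phosphite ester by bromide) is fast and clean at 0 °C.

Step 2
Reactants: 3 (S)-malic acid
Product: 4 2-[(2S,4S)-2-tert-butyl-5-oxo-1,3-dioxolan-4-yl]acetic acid
Conditions: pivalaldehyde (2 equiv), p-toluenesulfonic acid monohydrate (cat.), H2SO4 (cat.), pentane, reflux, Dean–Stark; recrystallise
Reagents that add atoms: pivalaldehyde (2,2-dimethylpropanal), CC(C)(C)C=O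
Why: Acid-catalysed acetalisation of the α-hydroxy acid (Seebach dioxolanone formation) gives the thermodynamically preferred cis isomer, so the malic stereocentre sets the acetal centre (S).

Step 3
Reactants: 4 2-[(2S,4S)-2-tert-butyl-5-oxo-1,3-dioxolan-4-yl]acetic acid; 2 1-(benzyloxy)-4-(bromomethyl)-2-methoxybenzene
Product: 6 2-[(2S,4S)-4-{[4-(benzyloxy)-3-methoxyphenyl]methyl}-2-tert-butyl-5-oxo-1,3-dioxolan-4-yl]acetic acid, via dilithium enolate 5 (not isolated)
Conditions: LiN(SiMe3)2 (2.1 equiv), THF, −78 °C, 45 min; then 2 (1.2 equiv), −78 → −30 °C; aq. HCl work-up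
Reagents that add atoms: none
Why: Seebach self-regeneration of stereocentres: the carboxylate/enolate dianion is alkylated anti to the tert-butyl group, so the benzyl group replaces H with retention and fixes the quaternary carbinol carbon (future C4, S).

Step 4
Reactants: 6 2-[(2S,4S)-4-{[4-(benzyloxy)-3-methoxyphenyl]methyl}-2-tert-butyl-5-oxo-1,3-dioxolan-4-yl]acetic acid
Product: 8 (4S)-4-{[4-(benzyloxy)-3-methoxyphenyl]methyl}-4-hydroxyoxolan-2-one, via dihydroxy acid 7 (not isolated)
Conditions: LiBH4 (4 equiv), THF, 0 °C → rt; then 2 M HCl to pH 1, rt, 2 h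
Reagents that add atoms: none
Why: Chemoselective borohydride reduction of the acylal-type dioxolanone carbonyl (the lithium carboxylate formed in situ is inert) gives the 3,4-dihydroxy acid, which lactonises under acid (γ-lactonisation) without touching the stereocentre.

Step 5
Reactants: 9 benzyl alcohol
Product: 10 benzyl chloromethyl ether
Conditions: paraformaldehyde (1.1 equiv), HCl (gas), neat, 20 °C; dry over CaCl2, distil under reduced pressure
Reagents that add atoms: formaldehyde (as paraformaldehyde), C=O; hydrogen chloride, Cl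
Why: Chloromethylation of an alcohol (hemiformal formation, then chloride substitution) gives the reagent fresh and free of the impurities in technical material.

Step 6
Reactants: 8 (4S)-4-{[4-(benzyloxy)-3-methoxyphenyl]methyl}-4-hydroxyoxolan-2-one; 10 benzyl chloromethyl ether
Product: 12 (3S,4S)-3-[(benzyloxy)methyl]-4-{[4-(benzyloxy)-3-methoxyphenyl]methyl}-4-hydroxyoxolan-2-one, via dilithium dianion 11 (not isolated)
Conditions: LiN(iPr)2 (2.2 equiv), THF, −78 → −40 °C; then 10 (1.3 equiv), DMPU, −78 → −45 °C; AcOH quench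
Reagents that add atoms: none
Why: Fráter–Seebach-type alkylation of the β-alkoxide lactone enolate: the electrophile is expected to enter anti to the solvated lithium alkoxide, placing CH2OBn trans to OH and cis to the benzyl group (C3; S here, R in the final oxolane only through a change in CIP priorities).

Step 7
Reactants: 13 guaiacol (2-methoxyphenol)
Product: 14 4-bromo-2-methoxyphenol
Conditions: N-bromosuccinimide (1.0 equiv), MeCN, 0 °C
Reagents that add atoms: N-bromosuccinimide, O=C1CCC(=O)N1Br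
Why: Electrophilic aromatic bromination goes para to the strongest donor, the free OH.

Step 8
Reactants: 14 4-bromo-2-methoxyphenol
Product: 15 2-(4-bromo-2-methoxyphenoxy)oxane (racemic)
Conditions: 3,4-dihydro-2H-pyran (1.5 equiv), pyridinium p-toluenesulfonate (5 mol%), CH2Cl2, rt
Reagents that add atoms: 3,4-dihydro-2H-pyran, C1=COCCC1
Why: Acid-catalysed addition of the phenol to the enol ether (tetrahydropyranyl acetal protection) gives a base-stable, acid-labile mask that survives organolithium chemistry.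

Step 9
Reactants: 15 2-(4-bromo-2-methoxyphenoxy)oxane; 12 (3S,4S)-3-[(benzyloxy)methyl]-4-{[4-(benzyloxy)-3-methoxyphenyl]methyl}-4-hydroxyoxolan-2-one
Product: 18 (2S,3R)-3-[(benzyloxy)methyl]-2-{[4-(benzyloxy)-3-methoxyphenyl]methyl}-4-[3-methoxy-4-(oxan-2-yloxy)phenyl]butane-1,2,4-triol (epimers at the benzylic carbinol and the acetal carbon), via aryllithium 16 (not isolated), via lactol 17 (not isolated)
Conditions: 15 (2.6 equiv), n-BuLi (2.5 equiv), THF, −78 °C, 30 min; add 12, −78 °C, 1 h; then AcOH/MeOH, CeCl3·7H2O (1.5 equiv), NaBH4 (3 equiv), −78 → −20 °C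
Reagents that add atoms: none
Why: Bromine–lithium exchange and 1,2-addition to the lactone stop at the lithium hemiketalate (one equivalent of 16 first deprotonates the tertiary OH); buffered NaBH4/CeCl3 (Luche) reduction of the ring-opened hydroxy ketone then gives the 1,4-diol, and the new carbinol centre need not be controlled because step 10 erases it.

Step 10
Reactants: 18 (2S,3R)-3-[(benzyloxy)methyl]-2-{[4-(benzyloxy)-3-methoxyphenyl]methyl}-4-[3-methoxy-4-(oxan-2-yloxy)phenyl]butane-1,2,4-triol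
Product: 22 (3S,4R,5S)-4-[(benzyloxy)methyl]-3-{[4-(benzyloxy)-3-methoxyphenyl]methyl}-5-(3,4-dimethoxyphenyl)oxolan-3-ol, via phenolic triol 19 (not isolated), via quinone methide 20 (not isolated), via phenolic oxolane 21 (not isolated)
Conditions: camphor-10-sulfonic acid (10 mol%), MeCN/H2O (20:1), 0 °C → rt (40 °C if slow), 2 h; then K2CO3 (4 equiv), MeI (3 equiv), 40 °C; chromatography removes any C5 epimer
Reagents that add atoms: iodomethane, CI
Why: The acid removes the acetal and dehydrates the p-hydroxybenzyl alcohol to the p-quinone methide, which the primary OH captures by a reversible 5-exo intramolecular oxa-Michael (1,6-conjugate) addition from either carbinol epimer, giving the thermodynamic isomer with aryl trans to CH2OBn (C2, S); Williamson O-methylation then fixes the phenol as its methyl ether.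

Step 11
Reactants: 22 (3S,4R,5S)-4-[(benzyloxy)methyl]-3-{[4-(benzyloxy)-3-methoxyphenyl]methyl}-5-(3,4-dimethoxyphenyl)oxolan-3-ol
Product: 23 (3S,4R,5S)-4-[(benzyloxy)methyl]-3-{[4-(benzyloxy)-3-methoxyphenyl]methyl}-5-(3,4-dimethoxyphenyl)oxolan-3-yl acetate
Conditions: Ac2O (6 equiv), 4-(dimethylamino)pyridine (1.5 equiv), Et3N (8 equiv), CH2Cl2, 40 °C, 24–48 h
Reagents that add atoms: acetic anhydride, CC(=O)OC(C)=O
Why: Nucleophilic-catalysed acyl transfer through the N-acetylpyridinium ion acetylates the only free hydroxyl, the hindered tertiary one, under basic conditions that leave the benzylic ring ether intact.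

Step 12
Reactants: 23 (3S,4R,5S)-4-[(benzyloxy)methyl]-3-{[4-(benzyloxy)-3-methoxyphenyl]methyl}-5-(3,4-dimethoxyphenyl)oxolan-3-yl acetate
Product: 24 (3S,4R,5S)-5-(3,4-dimethoxyphenyl)-3-[(4-hydroxy-3-methoxyphenyl)methyl]-4-(hydroxymethyl)oxolan-3-yl acetate (target)
Conditions: H2 (1 atm), Pd/C (10 wt% Pd, 10 mol%), EtOAc, rt; stopped at full conversion
Reagents that add atoms: none
Why: Catalytic hydrogenolysis cleaves the aryl and the primary alkyl benzyl ether under neutral conditions (no acetyl migration), faster than the hindered cyclic benzylic C–O bond of the oxolane.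

**Compound list**
1 | [4-(benzyloxy)-3-methoxyphenyl]methanol | COc1cc(CO)ccc1OCc1ccccc1 | starting material
2 | 1-(benzyloxy)-4-(bromomethyl)-2-methoxybenzene | COc1cc(CBr)ccc1OCc1ccccc1 | intermediate
3 | (S)-malic acid | OC(=O)C[C@H](O)C(=O)O | starting material
4 | 2-[(2S,4S)-2-tert-butyl-5-oxo-1,3-dioxolan-4-yl]acetic acid | CC(C)(C)[C@H]1O[C@@H](CC(=O)O)C(=O)O1 | intermediate
5 | dilithium carboxylate/enolate of 4 (not isolated) | CC(C)(C)[C@H]1OC(CC(=O)O[Li])=C(O[Li])O1 | intermediate
6 | 2-[(2S,4S)-4-{[4-(benzyloxy)-3-methoxyphenyl]methyl}-2-tert-butyl-5-oxo-1,3-dioxolan-4-yl]acetic acid | CC(C)(C)[C@H]1O[C@](CC(=O)O)(Cc2ccc(OCc3ccccc3)c(OC)c2)C(=O)O1 | intermediate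
7 | (3S)-3-{[4-(benzyloxy)-3-methoxyphenyl]methyl}-3,4-dihydroxybutanoic acid (not isolated) | OC(=O)C[C@](O)(CO)Cc1ccc(OCc2ccccc2)c(OC)c1 | intermediate
8 | (4S)-4-{[4-(benzyloxy)-3-methoxyphenyl]methyl}-4-hydroxyoxolan-2-one | O=C1C[C@@](O)(Cc2ccc(OCc3ccccc3)c(OC)c2)CO1 | intermediate
9 | benzyl alcohol | OCc1ccccc1 | starting material
10 | benzyl chloromethyl ether | ClCOCc1ccccc1 | intermediate
11 | dilithium alkoxide/enolate of 8 (not isolated) | [Li]OC1=C[C@@](O[Li])(Cc2ccc(OCc3ccccc3)c(OC)c2)CO1 | intermediate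
12 | (3S,4S)-3-[(benzyloxy)methyl]-4-{[4-(benzyloxy)-3-methoxyphenyl]methyl}-4-hydroxyoxolan-2-one | O=C1[C@@H](COCc2ccccc2)[C@@](O)(Cc2ccc(OCc3ccccc3)c(OC)c2)CO1 | intermediate
13 | guaiacol (2-methoxyphenol) | COc1ccccc1O | starting material
14 | 4-bromo-2-methoxyphenol | COc1cc(Br)ccc1O | intermediate
15 | 2-(4-bromo-2-methoxyphenoxy)oxane (racemic) | COc1cc(Br)ccc1OC1CCCCO1 | intermediate
16 | [3-methoxy-4-(oxan-2-yloxy)phenyl]lithium (not isolated) | [Li]c1ccc(OC2CCCCO2)c(OC)c1 | intermediate
17 | (3S,4S)-3-[(benzyloxy)methyl]-4-{[4-(benzyloxy)-3-methoxyphenyl]methyl}-2-[3-methoxy-4-(oxan-2-yloxy)phenyl]oxolane-2,4-diol, in equilibrium with its open hydroxy ketone (not isolated; C2 and acetal epimers) | COc1cc(C[C@@]2(O)COC(O)(c3ccc(OC4CCCCO4)c(OC)c3)[C@H]2COCc2ccccc2)ccc1OCc1ccccc1 | intermediate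
18 | (2S,3R)-3-[(benzyloxy)methyl]-2-{[4-(benzyloxy)-3-methoxyphenyl]methyl}-4-[3-methoxy-4-(oxan-2-yloxy)phenyl]butane-1,2,4-triol (C4 and acetal epimers) | COc1cc(C(O)[C@@H](COCc2ccccc2)[C@](O)(CO)Cc2ccc(OCc3ccccc3)c(OC)c2)ccc1OC1CCCCO1 | intermediate
19 | (2S,3R)-3-[(benzyloxy)methyl]-2-{[4-(benzyloxy)-3-methoxyphenyl]methyl}-4-(4-hydroxy-3-methoxyphenyl)butane-1,2,4-triol (not isolated; C4 epimers) | COc1cc(C(O)[C@@H](COCc2ccccc2)[C@](O)(CO)Cc2ccc(OCc3ccccc3)c(OC)c2)ccc1O | intermediate
20 | p-quinone methide from 19 by loss of water, a 4-alkylidene-2-methoxycyclohexa-2,5-dien-1-one with both stereocentres unchanged (not isolated) | COC1=CC(=C[C@@H](COCc2ccccc2)[C@](O)(CO)Cc2ccc(OCc3ccccc3)c(OC)c2)C=CC1=O | intermediate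
21 | 4-[(2S,3R,4S)-3-[(benzyloxy)methyl]-4-{[4-(benzyloxy)-3-methoxyphenyl]methyl}-4-hydroxyoxolan-2-yl]-2-methoxyphenol (not isolated) | COc1cc(C[C@@]2(O)CO[C@H](c3ccc(O)c(OC)c3)[C@H]2COCc2ccccc2)ccc1OCc1ccccc1 | intermediate
22 | (3S,4R,5S)-4-[(benzyloxy)methyl]-3-{[4-(benzyloxy)-3-methoxyphenyl]methyl}-5-(3,4-dimethoxyphenyl)oxolan-3-ol | COc1cc(C[C@@]2(O)CO[C@H](c3ccc(OC)c(OC)c3)[C@H]2COCc2ccccc2)ccc1OCc1ccccc1 | intermediate
23 | (3S,4R,5S)-4-[(benzyloxy)methyl]-3-{[4-(benzyloxy)-3-methoxyphenyl]methyl}-5-(3,4-dimethoxyphenyl)oxolan-3-yl acetate | COc1cc(C[C@@]2(OC(C)=O)CO[C@H](c3ccc(OC)c(OC)c3)[C@H]2COCc2ccccc2)ccc1OCc1ccccc1 | intermediate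
24 | (3S,4R,5S)-5-(3,4-dimethoxyphenyl)-3-[(4-hydroxy-3-methoxyphenyl)methyl]-4-(hydroxymethyl)oxolan-3-yl acetate | COc1cc(C[C@@]2(OC(C)=O)CO[C@H](c3ccc(OC)c(OC)c3)[C@H]2CO)ccc1O | target

**Step count**
Total step count: 12.
Longest linear sequence: 8 steps (2, 3, 4, 6, 9, 10, 11, 12 from (S)-malic acid 3; the path from alcohol 1 through step 1 is also 8). The branches from guaiacol 13 and from benzyl alcohol 9 are 6 steps each to the target.

**Three steps most likely to fail**

Step 6 (facial selectivity of the dianion alkylation next to a fully substituted carbinol carbon; possible O-alkylation). The fallback sets out from 8 and comes back at 12. Claisen formylation of 8 (NaH, ethyl formate, THF) gives the 3-(hydroxymethylidene) lactone F1. K2CO3 and benzyl bromide in acetone convert it into the benzyl enol ether F2 (alkene geometry is irrelevant). Hydroxyl-directed hydrogenation (H2, [Ir(cod)(PCy3)(py)]PF6, CH2Cl2) then delivers hydrogen to C3 from the face of the tertiary OH, so CH2OBn ends trans to OH, which is 12.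

Step 9 (the ring-opened β-hydroxy aryl ketone can undergo retro-aldol cleavage or epimerise at C3 before it is reduced; double addition is also possible). The fallback sets out from 12 and comes back at 18. Reduction of 12 with iBu2AlH (CH2Cl2, −78 °C) gives the lactol F3. Excess aryl Grignard reagent F4 (from 15 and Mg in THF) at 0 °C → rt opens the lactol to the hydroxy aldehyde and arylates it directly to 18, so no ketone stage is passed.

Step 10 (competing Friedel–Crafts closure of the benzylic cation/quinone methide onto the benzyloxy-methoxy ring, elimination to the styrene, or an unfavourable C2 ratio). The fallback sets out from 12 and comes back at 22. (3,4-Dimethoxyphenyl)lithium F5 (from commercial 4-bromo-1,2-dimethoxybenzene and n-BuLi, THF, −78 °C) adds to 12 to give the hemiketal F6. Ionic hydrogenation (Et3SiH, BF3·OEt2, CH2Cl2, −78 → 0 °C) reduces the aryl-stabilised oxocarbenium ion to 22 without opening the ring. BF3·OEt2 equilibrates any 2,3-cis isomer to the trans compound through reversible benzylic C–O ionisation. No phenol unmasking or methylation is then needed.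

**Further compounds**
F1 | step 6 | (4S)-4-{[4-(benzyloxy)-3-methoxyphenyl]methyl}-4-hydroxy-3-(hydroxymethylidene)oxolan-2-one | O=C1C(=CO)[C@@](O)(Cc2ccc(OCc3ccccc3)c(OC)c2)CO1
F2 | step 6 | (4S)-3-[(benzyloxy)methylidene]-4-{[4-(benzyloxy)-3-methoxyphenyl]methyl}-4-hydroxyoxolan-2-one | O=C1C(=COCc2ccccc2)[C@@](O)(Cc2ccc(OCc3ccccc3)c(OC)c2)CO1
F3 | step 9 | (3S,4S)-3-[(benzyloxy)methyl]-4-{[4-(benzyloxy)-3-methoxyphenyl]methyl}oxolane-2,4-diol | COc1cc(C[C@@]2(O)COC(O)[C@H]2COCc2ccccc2)ccc1OCc1ccccc1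
F4 | step 9 | [3-methoxy-4-(oxan-2-yloxy)phenyl]magnesium bromide | Br[Mg]c1ccc(OC2CCCCO2)c(OC)c1
F5 | step 10 | (3,4-dimethoxyphenyl)lithium | [Li]c1ccc(OC)c(OC)c1
F6 | step 10 | (3S,4S)-3-[(benzyloxy)methyl]-4-{[4-(benzyloxy)-3-methoxyphenyl]methyl}-2-(3,4-dimethoxyphenyl)oxolane-2,4-diol | COc1cc(C[C@@]2(O)COC(O)(c3ccc(OC)c(OC)c3)[C@H]2COCc2ccccc2)ccc1OCc1ccccc1
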